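Remark on the chemistry: locants follow germacrane numbering (ring carbons C1–C10; C11, C12 (carbonyl) and C13 (acetoxymethyl) on the lactone; C14 on C10, C15 on C4). Read this way the SMILES is (4S,8S,10R) with C5=C6 E (C4 cis to C7).

## The problem

The target is a ten-membered carbocycle C1–C10 that is bridged by oxygen from C4 to C1 (2,3-dihydrofuran ring O/C1/C2/C3/C4 with the enol ether C1=C2) and fused at C6–C7 to a γ-ylidene butenolide (ring O/C6/C7/C11/C12 with exocyclic C5=C6). Any closure of this bicyclo[6.2.1] core meets medium-ring strain, and it would have to be done in the presence of two easily destroyed π systems: the enol ether (acid) and the α-acetoxymethyl ylidene butenolide (base, nucleophiles, loss of acetate). The C5=C6 bond must be E (C4 cis to C7), the opposite of what open-chain ylidene butenolides prefer, so it is best formed inside the ring. Of the three stereocentres, the tertiary ether carbon C4 (S) is remote from the syn-related pair C8 (S, secondary ester) and C10 (R, tertiary carbinol); nothing relays C4 to the pair, but C8 can control C10 (1,3). The methacrylate, the allylic 13-acetate and the free C10 alcohol next to the enol ether restrict the end game to near-neutral conditions. The feature that opens the plan is this: O–C1(=C2)–C3–C4 is the 5-endo adduct of the C4 hydroxyl to a C1≡C2 triple bond, and the butenolide with C5=C6 is the oxidised form of a furan (O, C6, C7, C11, C12) that carries C5H2 on C6; with both replacements the core becomes a furan-fused cyclodec-1-en-6-yne, in which the rod C10–C1≡C2–C3 lies opposite the furan edge C6=C7 and the ring can be closed at C1–C10 by acetylide acylation.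

## Retrosynthesis

**Target 23 to 22 (cut O–C1, add H at C2).** The dihydrofuran is opened to the homopropargylic alcohol: the C4 hydroxyl and a C1≡C2 triple bond inside the carbocycle. The neighbouring option, dehydration of a C1 hemiketal, needs acid on a molecule whose enol ether and allylic C4–O bond are both acid-labile; the alkyne route is an isomerisation under neutral gold catalysis. Precursor 22 has one ring less and no enol ether. The forward step must deliver O4 to C1 only and must not ionise the C10 or C4 carbinols.

**22 to 19 (cut the lactone C12=O and C5=C6; remove the 13-acetyl).** The ylidene butenolide is traced to the furan of 19 by way of endoperoxide 20 and hydroxybutenolide 21. The furan is inert to every earlier reagent, whereas a butenolide would not survive organolithium or Grignard steps and would lose a 13-acyloxy group on γ-deprotonation. The C5=C6 geometry is then decided by the ring. Photooxygenation must take place at the furan only; the alkyne is inert to singlet oxygen, which is why this step precedes the gold step.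

**19 to 17 (cut the C8 ester, restore the silyl ether).** Methacryloylation of the only secondary alcohol (18) and removal of the O13 silyl group; no selectivity problem is expected because the other alcohols are tertiary.

**17 to 16 (cut C10–C14).** The tertiary carbinol is made by methyl addition to the ring ynone 16. Adding methyl last (not the alkyne last) is chosen because axial attack on the C8-alkoxide chelate then leaves the alkynyl and furyl ring bonds equatorial, which is the 8,10-syn arrangement of the target. C8 thus controls C10.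

**16 to 14 (cut C1–C10; key step).** The ten-membered ring is opened at the bond between the alkyne terminus and the carbonyl: acetylide plus Weinreb amide, by way of chelate 15. Compared with cuts at C2–C3 (acetylide and epoxide, slow), C5–C6 (no mild furan alkylation) or C8–C9, this cut uses the most acidic C–H of the molecule and an acyl donor that stops at the ketone stage, and it creates no stereocentre. Precursor 14 is a monocyclic furan with two ortho arms.

**14 to 10 and 11 (cut C8–C9).** Acetate aldol addition sets C8 by reagent control (adduct 12, then amide 13 and alkyne 14). An acetone aldol was set aside because a methyl ketone would be enolised in the ring closure and would put the alkyne, not the methyl group, in the nucleophile role.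

**10 to 8 and 6 (cut C5–C6).** The furan α-carbon next to the free hydroxymethyl arm of 8 (from diol 7) is lithiated and opens epoxide 6 at its CH2 end (9, then aldehyde 10). This brings in C4 as a finished stereocentre, which removes the remote-stereocentre problem.

**6 to 3 and 4, and 3 to 1.** Epoxide 6 is a 2-methylglycidol unit used at both ends: trimethylsilylacetylene 4 opens epoxy tosylate 3 (giving 5), and ring closure onto the tosylate regenerates an epoxide. Tosylate 3 comes from methallyl alcohol 1 by asymmetric epoxidation via 2.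

## Roads not taken

**Alternative 1:** the obvious plan: keep both heterocycles, cut C5=C6, and close the ring by intramolecular vinylogous aldol condensation of seco-aldehyde A1 (butenolide γ-carbon C6 onto the C5 aldehyde). A1 must carry the acid-labile enol ether through fragment assembly, and its butenolide needs a regiochemically defined 3,4-disubstituted 2(5H)-furanone that the symmetric furan diol does not give directly. The γ-deprotonated butenolide would expel an acyloxy group at C13, which forces silyl protection and late ester exchange on the finished, sensitive bicycle. Closure has to form the bridged nine-membered oxa-ring with no rigid spacer. The chosen plan makes both sensitive rings after ring closure, from inert groups, and is estimated to be about six steps shorter.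

**Alternative 2:** the biomimetic plan: cut O–C4 and C5=C6 transannularly, i.e. treat the 1-oxo-4,5-epoxide A2 with acid or base so that the C1 enol oxygen opens the epoxide at C4 and C5–OH is lost by E1cB. A2 is no simpler than the target: the ten-membered ring is already present, and three more stereocentres (C4, C5, C6) must be set relative to C8 and C10 on a flexible ring. The cascade also exposes the product to the conditions that ionise its own C4–O bond. The ring-closure problem is left untouched.

**Alternative 3:** a bicycle cleavage: C1 and C6 are both at the ketone level and 1,6-related, so the C1=C6 bond of the octalin A3 (cadinane skeleton) could be cleaved oxidatively to dione A4, which would fold into the C1 hemiketal and the hydroxybutenolide and then be dehydrated twice. In A3, C4 sits on ring A and C8/C10 on ring B across a flat tetrasubstituted alkene, so no relay of configuration is available. The tetrasubstituted C7 alkylidene ester of defined geometry has no reliable construction on that hindered dienyl system. Ozone would have to choose among three alkenes, and 1,6-diones are prone to transannular aldol reaction. The chosen plan keeps the idea of a temporary element (the ring alkyne) but brings C4 in as an enantiopure epoxide.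

Key step: step 9

## Route

Step 1
Reactants: 1 2-methylprop-2-en-1-ol
Product: 3 (S)-(2-methyloxiran-2-yl)methyl 4-methylbenzenesulfonate, via (R)-2-methylglycidol 2 (not isolated)
Conditions: Ti(OiPr)4 (5 mol%), D-(−)-diisopropyl tartrate (6 mol%), cumene hydroperoxide, 3 Å MS, CH2Cl2, −20 °C; then TsCl, Et3N, DMAP (cat.), −10 °C
Reagents that add atoms: cumene hydroperoxide CC(C)(OO)c1ccccc1; 4-methylbenzenesulfonyl chloride Cc1ccc(cc1)S(=O)(=O)Cl
Why: Sharpless asymmetric epoxidation with derivatisation in the same flask; the D-tartrate catalyst should deliver oxygen to the face that gives (R)-2, and sulfonylation avoids isolating the water-soluble epoxy alcohol (the descriptor becomes S only because the sulfonate changes the CIP ranks).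

Step 2
Reactants: 3 (S)-(2-methyloxiran-2-yl)methyl 4-methylbenzenesulfonate; 4 ethynyl(trimethyl)silane
Product: 5 (S)-2-hydroxy-2-methyl-5-(trimethylsilyl)pent-4-yn-1-yl 4-methylbenzenesulfonate
Conditions: 4, n-BuLi, THF, −78 °C; BF3·OEt2; then 3, −78 °C
Reagents that add atoms: none
Why: Yamaguchi–Hirao alkynylation: the BF3-activated epoxide is opened by the lithium acetylide at its CH2 carbon, which at −78 °C is far faster than displacement of the sulfonate; the quaternary carbon keeps its C–O bond, so its configuration is untouched.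

Step 3
Reactants: 5 (S)-2-hydroxy-2-methyl-5-(trimethylsilyl)pent-4-yn-1-yl 4-methylbenzenesulfonate
Product: 6 (S)-trimethyl[3-(2-methyloxiran-2-yl)prop-1-yn-1-yl]silane
Conditions: NaH, THF, 0 → 20 °C
Reagents that add atoms: none
Why: Intramolecular Williamson etherification (3-exo-tet): the tertiary alkoxide displaces the primary sulfonate, which moves the epoxide to the other CH2 arm without touching the stereocentre; NaH, not K2CO3/MeOH, keeps the alkynyl silyl group.

Step 4
Reactants: 7 furan-3,4-diyldimethanol
Product: 8 [4-({[tert-butyl(dimethyl)silyl]oxy}methyl)furan-3-yl]methanol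
Conditions: NaH (1.0 equiv), THF, 0 °C; then TBSCl, 20 °C
Reagents that add atoms: tert-butyl(chloro)dimethylsilane CC(C)(C)[Si](C)(C)Cl
Why: Monosilylation of a symmetrical diol through its monosodium alkoxide; the two arms of 7 are equivalent, so only mono- versus bis-silylation has to be controlled.

Step 5
Reactants: 8 [4-({[tert-butyl(dimethyl)silyl]oxy}methyl)furan-3-yl]methanol; 6 (S)-trimethyl[3-(2-methyloxiran-2-yl)prop-1-yn-1-yl]silane
Product: 9 (S)-1-[4-({[tert-butyl(dimethyl)silyl]oxy}methyl)-3-(hydroxymethyl)furan-2-yl]-2-methyl-5-(trimethylsilyl)pent-4-yn-2-ol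
Conditions: 8, n-BuLi (2.2 equiv), THF, −78 → 0 °C; then 6, BF3·OEt2, −78 °C
Reagents that add atoms: none
Why: Alkoxide-directed lithiation puts the second lithium on the furan α-carbon next to CH2OLi (C6); BF3-assisted SN2 opening of 6 at its CH2 terminus then forms C5–C6. The C4 stereocentre is brought in by 6 and is not involved, and the low temperature keeps the aryllithium from attacking the alkynyl silicon.

Step 6
Reactants: 9 (S)-1-[4-({[tert-butyl(dimethyl)silyl]oxy}methyl)-3-(hydroxymethyl)furan-2-yl]-2-methyl-5-(trimethylsilyl)pent-4-yn-2-ol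
Product: 10 4-({[tert-butyl(dimethyl)silyl]oxy}methyl)-2-[(S)-2-hydroxy-2-methyl-5-(trimethylsilyl)pent-4-yn-1-yl]furan-3-carbaldehyde
Conditions: MnO2, CH2Cl2, 20 °C
Reagents that add atoms: none
Why: Manganese dioxide oxidises only the furylic (benzylic-type) primary alcohol; the tertiary alcohol cannot be oxidised.

Step 7
Reactants: 10 4-({[tert-butyl(dimethyl)silyl]oxy}methyl)-2-[(S)-2-hydroxy-2-methyl-5-(trimethylsilyl)pent-4-yn-1-yl]furan-3-carbaldehyde; 11 (S)-2-hydroxy-1,2,2-triphenylethyl acetate
Product: 12 (S)-2-hydroxy-1,2,2-triphenylethyl (S)-3-{4-({[tert-butyl(dimethyl)silyl]oxy}methyl)-2-[(S)-2-hydroxy-2-methyl-5-(trimethylsilyl)pent-4-yn-1-yl]furan-3-yl}-3-hydroxypropanoate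
Conditions: 11 (2.5 equiv), LDA (5 equiv), THF, −78 → 0 °C; MgBr2·OEt2, −78 °C; then 10, −100 °C
Reagents that add atoms: none
Why: Auxiliary-controlled acetate aldol addition of the doubly deprotonated triphenylglycol acetate (HYTRA); the (S)-reagent should give the (S)-carbinol at C8 with aldehydes whose substituent outranks the CH2C(=O) arm (reagent control), and the excess enolate absorbs the free C4 hydroxyl proton.

Step 8
Reactants: 12 (S)-2-hydroxy-1,2,2-triphenylethyl (S)-3-{4-({[tert-butyl(dimethyl)silyl]oxy}methyl)-2-[(S)-2-hydroxy-2-methyl-5-(trimethylsilyl)pent-4-yn-1-yl]furan-3-yl}-3-hydroxypropanoate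
Product: 14 (S)-3-{4-({[tert-butyl(dimethyl)silyl]oxy}methyl)-2-[(S)-2-hydroxy-2-methylpent-4-yn-1-yl]furan-3-yl}-3-hydroxy-N-methoxy-N-methylpropanamide, via C-silylated Weinreb amide 13 (not isolated)
Conditions: MeNH(OMe)·HCl, i-PrMgCl, THF, −20 → 0 °C; then K2CO3, MeOH, 20 °C
Reagents that add atoms: N,O-dimethylhydroxylamine hydrochloride CNOC.Cl
Why: Aminolysis of the ester by the chloromagnesium amide of N,O-dimethylhydroxylamine releases the auxiliary diol and gives the Weinreb amide; methanolysis then removes only the silyl group on the alkyne (the silyl ether on oxygen stays).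

Step 9
Reactants: 14 (S)-3-{4-({[tert-butyl(dimethyl)silyl]oxy}methyl)-2-[(S)-2-hydroxy-2-methylpent-4-yn-1-yl]furan-3-yl}-3-hydroxy-N-methoxy-N-methylpropanamide
Product: 16 (4S,8S)-13-[(tert-butyldimethylsilyl)oxy]-4,8-dihydroxy-14-nor-6,12-epoxygermacra-6,11-dien-1-yn-10-one (ten-membered ring C1–C10 with C1≡C2 and C10=O fused at C6–C7 to the furan), via lithium hemiaminal chelate 15 (not isolated)
Conditions: LDA (3.1 equiv), THF, −78 °C, slow addition of 14 (final 2 mM), −78 → −30 °C; then AcOH, −78 °C
Reagents that add atoms: none
Why: Proposed new method: LDA removes the two hydroxyl protons and the alkyne proton of 14 (the α-protons of the tertiary amide are about six pK units less acidic and are further shielded by the adjacent C8 alkoxide), and the C1 acetylide adds to the Weinreb carbonyl C10 to give the five-membered N–O lithium chelate 15, which cannot collapse before the acidic quench and therefore cannot over-react, enolise or undergo retro-aldol cleavage. The closest known reaction types are the intermolecular Weinreb ynone synthesis and the intramolecular acetylide-to-carbonyl additions that close the nine- and ten-membered carbocycles of enediyne antibiotics; new is their combination in the closure of a cycloalkynone. The ring formed is the ten-membered carbocycle C1–C10, closed at C1–C10 by a 10-exo-trig attack on the amide carbonyl. No stereocentre is created, so C4 and C8 are simply carried through. The selectivity needed is ring closure over oligomerisation: both arms sit on adjacent carbons of the planar furan (C6, C7), the electrophilic arm is only three atoms long, and the C10–C1≡C2–C3 unit has to bend no more than in cyclodecyne, whose strain is modest; slow addition at high dilution keeps the stationary concentration low. Quenching with AcOH at −78 °C releases 16 without base, so that the β-hydroxy ynone does not close to a dihydropyranone; 16 is used at once.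

Step 10
Reactants: 16 (4S,8S)-13-[(tert-butyldimethylsilyl)oxy]-4,8-dihydroxy-14-nor-6,12-epoxygermacra-6,11-dien-1-yn-10-one
Product: 17 (4S,8S,10R)-13-[(tert-butyldimethylsilyl)oxy]-6,12-epoxygermacra-6,11-dien-1-yne-4,8,10-triol
Conditions: MeMgBr (4 equiv), THF/CH2Cl2, −78 °C
Reagents that add atoms: methylmagnesium bromide C[Mg]Br
Why: Chelate-controlled (Cram-type) 1,2-addition: the magnesium alkoxide at C8 binds the C10 carbonyl in a six-membered chelate and methyl enters axially while the alkynyl and furyl ring bonds stay equatorial, the same course that gives syn-1,3-diols in the Narasaka–Prasad reduction; this should set C10 as R (8,10-syn). The hard Grignard reagent attacks the carbonyl carbon, not C2.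

Step 11
Reactants: 17 (4S,8S,10R)-13-[(tert-butyldimethylsilyl)oxy]-6,12-epoxygermacra-6,11-dien-1-yne-4,8,10-triol
Product: 18 (4S,8S,10R)-13-[(tert-butyldimethylsilyl)oxy]-4,10-dihydroxy-6,12-epoxygermacra-6,11-dien-1-yn-8-yl 2-methylprop-2-enoate
Conditions: methacrylic anhydride, Et3N, DMAP (cat.), CH2Cl2, 0 °C
Reagents that add atoms: methacrylic anhydride C=C(C)C(=O)OC(=O)C(C)=C
Why: DMAP-catalysed acylation reaches only the secondary C8 alcohol; the tertiary alcohols at C4 and C10 are inert under these conditions, so no protection is needed.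

Step 12
Reactants: 18 (4S,8S,10R)-13-[(tert-butyldimethylsilyl)oxy]-4,10-dihydroxy-6,12-epoxygermacra-6,11-dien-1-yn-8-yl 2-methylprop-2-enoate
Product: 19 (4S,8S,10R)-4,10,13-trihydroxy-6,12-epoxygermacra-6,11-dien-1-yn-8-yl 2-methylprop-2-enoate
Conditions: HF·pyridine, pyridine, THF, 0 °C
Reagents that add atoms: none
Why: Buffered fluoride cleaves the primary furylmethyl silyl ether without free base, which avoids migration of the methacryloyl group from O8 to the neighbouring O13.

Step 13
Reactants: 19 (4S,8S,10R)-4,10,13-trihydroxy-6,12-epoxygermacra-6,11-dien-1-yn-8-yl 2-methylprop-2-enoate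
Product: 22 (4S,5E,8S,10R)-13-acetoxy-4,10-dihydroxy-8-(methacryloyloxy)germacra-5,7(11)-dien-1-yn-12,6-olide, via furan endoperoxide 20 (not isolated), via hydroxybutenolide 21 (not isolated)
Conditions: O2, hν, tetraphenylporphyrin (cat.), i-Pr2NEt, CH2Cl2, −78 °C; then Ac2O, Et3N, DMAP (cat.), −78 → 20 °C
Reagents that add atoms: dioxygen O=O; acetic anhydride CC(=O)OC(C)=O
Why: [4+2] addition of singlet oxygen to the furan, then Kornblum–DeLaMare opening (the base removes the only furan α-hydrogen, at C12, which fixes C12 as the carbonyl carbon), then acetylation of O13 and enol-lactonisation of the 4-oxo-2-enoic acid form of 21 through its mixed anhydride. The new C5=C6 bond lies in the ten-membered ring beside the triple bond and can only be cis in the ring, which is the E geometry of the target; the alkyne and the methacrylate do not react with singlet oxygen at this temperature.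

Step 14
Reactants: 22 (4S,5E,8S,10R)-13-acetoxy-4,10-dihydroxy-8-(methacryloyloxy)germacra-5,7(11)-dien-1-yn-12,6-olide
Product: 23 (4S,5E,8S,10R)-13-acetoxy-1,4-epoxy-10-hydroxy-8-(methacryloyloxy)germacra-1,5,7(11)-trien-12,6-olide (target, CNP0394509.2)
Conditions: (Ph3P)AuNTf2 (3 mol%), 2,6-di-tert-butylpyridine (10 mol%), 4 Å MS, CH2Cl2, 0 → 20 °C
Reagents that add atoms: none
Why: Gold-catalysed 5-endo-dig hydroalkoxylation of a homopropargylic alcohol: the C4 hydroxyl adds anti across the gold-activated C1≡C2 bond (attack at C2 would give an oxetane), and protodeauration gives the C1=C2 enol ether; relief of cycloalkyne strain assists. No stereocentre is formed or broken because the C4–O bond is kept, and the hindered pyridine keeps the medium free of acid.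

## Compound list

1 | 2-methylprop-2-en-1-ol | C=C(C)CO | starting material
2 | (R)-(2-methyloxiran-2-yl)methanol | C[C@@]1(CO)CO1 | intermediate (not isolated)
3 | (S)-(2-methyloxiran-2-yl)methyl 4-methylbenzenesulfonate | C[C@@]1(COS(=O)(=O)c2ccc(C)cc2)CO1 | intermediate
4 | ethynyl(trimethyl)silane | C#C[Si](C)(C)C | starting material
5 | (S)-2-hydroxy-2-methyl-5-(trimethylsilyl)pent-4-yn-1-yl 4-methylbenzenesulfonate | C[Si](C)(C)C#CC[C@@](C)(COS(=O)(=O)c1ccc(C)cc1)O | intermediate
6 | (S)-trimethyl[3-(2-methyloxiran-2-yl)prop-1-yn-1-yl]silane | C[Si](C)(C)C#CC[C@@]1(C)CO1 | intermediate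
7 | furan-3,4-diyldimethanol | OCc1cocc1CO | starting material
8 | [4-({[tert-butyl(dimethyl)silyl]oxy}methyl)furan-3-yl]methanol | OCc1cocc1CO[Si](C)(C)C(C)(C)C | intermediate
9 | (S)-1-[4-({[tert-butyl(dimethyl)silyl]oxy}methyl)-3-(hydroxymethyl)furan-2-yl]-2-methyl-5-(trimethylsilyl)pent-4-yn-2-ol | OCc1c(C[C@@](C)(O)CC#C[Si](C)(C)C)occ1CO[Si](C)(C)C(C)(C)C | intermediate
10 | 4-({[tert-butyl(dimethyl)silyl]oxy}methyl)-2-[(S)-2-hydroxy-2-methyl-5-(trimethylsilyl)pent-4-yn-1-yl]furan-3-carbaldehyde | O=Cc1c(C[C@@](C)(O)CC#C[Si](C)(C)C)occ1CO[Si](C)(C)C(C)(C)C | intermediate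
11 | (S)-2-hydroxy-1,2,2-triphenylethyl acetate | CC(=O)O[C@@H](c1ccccc1)C(O)(c1ccccc1)c1ccccc1 | starting material
12 | (S)-2-hydroxy-1,2,2-triphenylethyl (S)-3-{4-({[tert-butyl(dimethyl)silyl]oxy}methyl)-2-[(S)-2-hydroxy-2-methyl-5-(trimethylsilyl)pent-4-yn-1-yl]furan-3-yl}-3-hydroxypropanoate | O[C@@H](CC(=O)O[C@@H](c1ccccc1)C(O)(c1ccccc1)c1ccccc1)c1c(C[C@@](C)(O)CC#C[Si](C)(C)C)occ1CO[Si](C)(C)C(C)(C)C | intermediate
13 | (S)-3-{4-({[tert-butyl(dimethyl)silyl]oxy}methyl)-2-[(S)-2-hydroxy-2-methyl-5-(trimethylsilyl)pent-4-yn-1-yl]furan-3-yl}-3-hydroxy-N-methoxy-N-methylpropanamide | CON(C)C(=O)C[C@H](O)c1c(C[C@@](C)(O)CC#C[Si](C)(C)C)occ1CO[Si](C)(C)C(C)(C)C | intermediate (not isolated)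
14 | (S)-3-{4-({[tert-butyl(dimethyl)silyl]oxy}methyl)-2-[(S)-2-hydroxy-2-methylpent-4-yn-1-yl]furan-3-yl}-3-hydroxy-N-methoxy-N-methylpropanamide | CON(C)C(=O)C[C@H](O)c1c(C[C@@](C)(O)CC#C)occ1CO[Si](C)(C)C(C)(C)C | intermediate
15 | trilithium salt of the cyclic C10 N-methoxy-N-methyl hemiaminal (tetrahedral adduct of the C1 acetylide to the amide; C10 configuration not defined) | [Li+].[Li+].[Li+].[O-][C@H]1CC([O-])(N(C)OC)C#CC[C@](C)([O-])Cc2occ(CO[Si](C)(C)C(C)(C)C)c21 | intermediate (not isolated)
16 | (4S,8S)-13-[(tert-butyldimethylsilyl)oxy]-4,8-dihydroxy-14-nor-6,12-epoxygermacra-6,11-dien-1-yn-10-one | O[C@H]1CC(=O)C#CC[C@](C)(O)Cc2occ(CO[Si](C)(C)C(C)(C)C)c21 | intermediate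
17 | (4S,8S,10R)-13-[(tert-butyldimethylsilyl)oxy]-6,12-epoxygermacra-6,11-dien-1-yne-4,8,10-triol | O[C@H]1C[C@@](C)(O)C#CC[C@](C)(O)Cc2occ(CO[Si](C)(C)C(C)(C)C)c21 | intermediate
18 | (4S,8S,10R)-13-[(tert-butyldimethylsilyl)oxy]-4,10-dihydroxy-6,12-epoxygermacra-6,11-dien-1-yn-8-yl 2-methylprop-2-enoate | C=C(C)C(=O)O[C@H]1C[C@@](C)(O)C#CC[C@](C)(O)Cc2occ(CO[Si](C)(C)C(C)(C)C)c21 | intermediate
19 | (4S,8S,10R)-4,10,13-trihydroxy-6,12-epoxygermacra-6,11-dien-1-yn-8-yl 2-methylprop-2-enoate | C=C(C)C(=O)O[C@H]1C[C@@](C)(O)C#CC[C@](C)(O)Cc2occ(CO)c21 | intermediate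
20 | 6,12-epidioxy adduct of 19 (2,3,7-trioxabicyclo[2.2.1]hept-5-ene across C6 and C12; mixture at C6/C12) | C=C(C)C(=O)O[C@H]1C[C@@](C)(O)C#CC[C@](C)(O)CC23OOC(O2)C(CO)=C31 | intermediate (not isolated)
21 | (4S,8S,10R)-4,6,10,13-tetrahydroxy-8-(methacryloyloxy)germacr-7(11)-en-1-yn-12,6-olide (C6 epimers, in equilibrium with the 4-oxo-2-enoic acid) | C=C(C)C(=O)O[C@H]1C[C@@](C)(O)C#CC[C@](C)(O)CC2(O)OC(=O)C(CO)=C21 | intermediate (not isolated)
22 | (4S,5E,8S,10R)-13-acetoxy-4,10-dihydroxy-8-(methacryloyloxy)germacra-5,7(11)-dien-1-yn-12,6-olide | C=C(C)C(=O)O[C@H]1C[C@@](C)(O)C#CC[C@](C)(O)/C=C2/OC(=O)C(COC(C)=O)=C21 | intermediate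
23 | (4S,5E,8S,10R)-13-acetoxy-1,4-epoxy-10-hydroxy-8-(methacryloyloxy)germacra-1,5,7(11)-trien-12,6-olide | C=C(C)C(=O)O[C@H]1C[C@@](C)(O)C2=CC[C@@](C)(/C=C3/OC(=O)C(COC(C)=O)=C31)O2 | target

## Step count and least certain steps

Total step count: 14. Longest linear sequence: 13 (steps 1–3 and 5–14; the furan line, steps 4–14, is 11).

**Step 9 (key step, proposed new method).** Most likely failure: intermolecular acylation (oligomerisation) outruns ring closure, because the alkyne has to bend in the transition state; deprotonation next to the amide or base-induced loss of formaldehyde from the N-methoxy group could also compete with acetylide formation. Fallback by known chemistry, setting out from 14: both hydroxyls are silylated (Et3SiOTf, 2,6-lutidine) to the bis(triethylsilyl) ether F1. DIBAL-H at −78 °C reduces the Weinreb amide to the aldehyde F2. The ring is then closed by the acetylide-to-aldehyde addition established for ten-membered enediyne carbocycles (LiN(SiMe3)2, CeCl3, THF, −78 °C, high dilution) to give the cyclic propargylic alcohol F3 as a C10 epimer mixture. Dess–Martin oxidation gives the bis-silylated ynone F4, and PPTS in MeOH at 0 °C removes the two triethylsilyl groups; the route is rejoined at 16.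

**Step 10.** Most likely failure: poor facial selectivity at C10, because the conformational bias of the strained ring may compete with the chelate; conjugate addition, or closure of the C8 alkoxide onto C2, are further risks. Fallback for the case that addition proves anti-selective with respect to C8: the C8 centre is entered with the opposite configuration and corrected during esterification. Setting out from 10, the acetate aldol with (R)-2-hydroxy-1,2,2-triphenylethyl acetate gives the 8R adduct F5. Amide formation and methanolysis as in step 8 pass through the C-silylated amide F6 to the 8R alkyne F7. Ring closure as in step 9 passes through the chelate F8 to the 8R ynone F9. Methyl addition then gives the (8R,10R)-triol F10. Mitsunobu esterification with methacrylic acid (PPh3, diisopropyl azodicarboxylate) inverts C8 and installs the ester in one operation; the route is rejoined at 18.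

**Step 14.** Most likely failure: ionisation of the tertiary propargylic C10 alcohol (Meyer–Schuster-type rearrangement) or of the allylic C4 alcohol by the cationic gold catalyst, and acid-promoted addition of water to the strained enol ether during isolation. Fallback, setting out from 22: the gold-catalysed cyclisation is run in the presence of MeOH, so that the enol ether is trapped as the cyclic C1 methyl ketal F11, which can be purified. Silyl triflate-mediated ketal-to-enol-ether elimination (Me3SiOTf, i-Pr2NEt, −20 °C) then gives the enol ether as its C10 trimethylsilyl ether F12, and Et3N·3HF removes the silyl group; the route is rejoined at 23.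

**Step 5.** Most likely failure: lithiation beside the silyloxymethyl arm (C12) followed by oxygen-to-carbon silyl migration, or slow opening of the hindered epoxide with attack of the aryllithium on the alkynyl silicon. Fallback that removes the regiochemical question, setting out from 7: the unprotected diol is lithiated three times (n-BuLi, 3.3 equiv; both arms are equivalent, so either α-position is the right one) and alkylated with 6 as in step 5 to give the triol F13. The less hindered C13 hydroxyl is then silylated selectively (TBSCl, imidazole, −20 °C); the route is rejoined at 9.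

**Step 13.** Most likely failure: incomplete enol-lactonisation (the hydroxybutenolide persists), acetylation of the tertiary alcohols if the second stage is forced, or competing ene-type oxygenation. Fallback without singlet oxygen, setting out from 19: the furan is opened oxidatively with N-bromosuccinimide (NaHCO3, aqueous THF, −20 °C) to the Z-configured keto aldehyde F14, and Pinnick oxidation (NaClO2, NaH2PO4, 2-methylbut-2-ene) converts the aldehyde into the acid; the route is rejoined at 21, which is treated with Ac2O/Et3N/DMAP as in the second stage of step 13.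

## Further compounds

F1 | step 9 | (S)-3-{4-({[tert-butyl(dimethyl)silyl]oxy}methyl)-2-[(S)-2-methyl-2-(triethylsilyloxy)pent-4-yn-1-yl]furan-3-yl}-N-methoxy-N-methyl-3-(triethylsilyloxy)propanamide | CON(C)C(=O)C[C@H](O[Si](CC)(CC)CC)c1c(C[C@@](C)(O[Si](CC)(CC)CC)CC#C)occ1CO[Si](C)(C)C(C)(C)C
F2 | step 9 | (S)-3-{4-({[tert-butyl(dimethyl)silyl]oxy}methyl)-2-[(S)-2-methyl-2-(triethylsilyloxy)pent-4-yn-1-yl]furan-3-yl}-3-(triethylsilyloxy)propanal | O=CC[C@H](O[Si](CC)(CC)CC)c1c(C[C@@](C)(O[Si](CC)(CC)CC)CC#C)occ1CO[Si](C)(C)C(C)(C)C
F3 | step 9 | (4S,8S)-13-[(tert-butyldimethylsilyl)oxy]-4,8-bis(triethylsilyloxy)-14-nor-6,12-epoxygermacra-6,11-dien-1-yn-10-ol (C10 epimers) | CC[Si](CC)(CC)O[C@H]1CC(O)C#CC[C@](C)(O[Si](CC)(CC)CC)Cc2occ(CO[Si](C)(C)C(C)(C)C)c21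
F4 | step 9 | (4S,8S)-13-[(tert-butyldimethylsilyl)oxy]-4,8-bis(triethylsilyloxy)-14-nor-6,12-epoxygermacra-6,11-dien-1-yn-10-one | CC[Si](CC)(CC)O[C@H]1CC(=O)C#CC[C@](C)(O[Si](CC)(CC)CC)Cc2occ(CO[Si](C)(C)C(C)(C)C)c21
F5 | step 10 | (R)-2-hydroxy-1,2,2-triphenylethyl (R)-3-{4-({[tert-butyl(dimethyl)silyl]oxy}methyl)-2-[(S)-2-hydroxy-2-methyl-5-(trimethylsilyl)pent-4-yn-1-yl]furan-3-yl}-3-hydroxypropanoate | O[C@H](CC(=O)O[C@H](c1ccccc1)C(O)(c1ccccc1)c1ccccc1)c1c(C[C@@](C)(O)CC#C[Si](C)(C)C)occ1CO[Si](C)(C)C(C)(C)C
F6 | step 10 | (R)-3-{4-({[tert-butyl(dimethyl)silyl]oxy}methyl)-2-[(S)-2-hydroxy-2-methyl-5-(trimethylsilyl)pent-4-yn-1-yl]furan-3-yl}-3-hydroxy-N-methoxy-N-methylpropanamide | CON(C)C(=O)C[C@@H](O)c1c(C[C@@](C)(O)CC#C[Si](C)(C)C)occ1CO[Si](C)(C)C(C)(C)C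
F7 | step 10 | (R)-3-{4-({[tert-butyl(dimethyl)silyl]oxy}methyl)-2-[(S)-2-hydroxy-2-methylpent-4-yn-1-yl]furan-3-yl}-3-hydroxy-N-methoxy-N-methylpropanamide | CON(C)C(=O)C[C@@H](O)c1c(C[C@@](C)(O)CC#C)occ1CO[Si](C)(C)C(C)(C)C
F8 | step 10 | trilithium salt of the cyclic C10 N-methoxy-N-methyl hemiaminal of the 8R series (C10 configuration not defined) | [Li+].[Li+].[Li+].[O-][C@@H]1CC([O-])(N(C)OC)C#CC[C@](C)([O-])Cc2occ(CO[Si](C)(C)C(C)(C)C)c21
F9 | step 10 | (4S,8R)-13-[(tert-butyldimethylsilyl)oxy]-4,8-dihydroxy-14-nor-6,12-epoxygermacra-6,11-dien-1-yn-10-one | O[C@@H]1CC(=O)C#CC[C@](C)(O)Cc2occ(CO[Si](C)(C)C(C)(C)C)c21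
F10 | step 10 | (4S,8R,10R)-13-[(tert-butyldimethylsilyl)oxy]-6,12-epoxygermacra-6,11-dien-1-yne-4,8,10-triol | O[C@@H]1C[C@@](C)(O)C#CC[C@](C)(O)Cc2occ(CO[Si](C)(C)C(C)(C)C)c21
F11 | step 14 | (4S,5E,8S,10R)-13-acetoxy-1,4-epoxy-10-hydroxy-1-methoxy-8-(methacryloyloxy)germacra-5,7(11)-dien-12,6-olide (C1 epimers) | C=C(C)C(=O)O[C@H]1C[C@@](C)(O)C2(OC)CC[C@@](C)(/C=C3/OC(=O)C(COC(C)=O)=C31)O2
F12 | step 14 | (4S,5E,8S,10R)-13-acetoxy-1,4-epoxy-8-(methacryloyloxy)-10-(trimethylsilyloxy)germacra-1,5,7(11)-trien-12,6-olide | C=C(C)C(=O)O[C@H]1C[C@@](C)(O[Si](C)(C)C)C2=CC[C@@](C)(/C=C3/OC(=O)C(COC(C)=O)=C31)O2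
F13 | step 5 | (S)-1-[3,4-bis(hydroxymethyl)furan-2-yl]-2-methyl-5-(trimethylsilyl)pent-4-yn-2-ol | OCc1c(C[C@@](C)(O)CC#C[Si](C)(C)C)occ1CO
F14 | step 13 | (4S,7Z,8S,10R)-4,10,13-trihydroxy-8-(methacryloyloxy)-6-oxogermacr-7(11)-en-1-yn-12-al | C=C(C)C(=O)O[C@H]1C[C@@](C)(O)C#CC[C@](C)(O)CC(=O)/C1=C(/CO)C=O
A1 | alternative 1 | (S)-1-[4-({[tert-butyl(dimethyl)silyl]oxy}methyl)-5-oxo-2,5-dihydrofuran-3-yl]-3-[(S)-5-formyl-5-methyl-4,5-dihydrofuran-2-yl]-3-hydroxybutyl 2-methylprop-2-enoate (seco-aldehyde; 10R at the carbinol) | C=C(C)C(=O)O[C@@H](C[C@@](C)(O)C1=CC[C@@](C)(C=O)O1)C1=C(CO[Si](C)(C)C(C)(C)C)C(=O)OC1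
A2 | alternative 2 | (8S,10R)-13-acetoxy-4,5-epoxy-10-hydroxy-8-(methacryloyloxy)-1-oxogermacr-7(11)-en-12,6-olide (C4 drawn with the configuration that ring opening with inversion requires; C5 and C6 left open) | C=C(C)C(=O)O[C@H]1C[C@@](C)(O)C(=O)CC[C@@]2(C)OC2C2OC(=O)C(COC(C)=O)=C21
A3 | alternative 3 | methyl (4S,8S,10R)-13-acetoxy-4,10-dihydroxy-8-(methacryloyloxy)cadina-1(6),7(11)-dien-12-oate (octalin with a C1–C6 bond; C12 cis to C6) | C=C(C)C(=O)O[C@H]1C[C@@](C)(O)C2=C(C[C@@](C)(O)CC2)/C1=C(/COC(C)=O)C(=O)OC
A4 | alternative 3 | methyl (4S,8S,10R)-13-acetoxy-4,10-dihydroxy-8-(methacryloyloxy)-1,6-dioxogermacr-7(11)-en-12-oate | C=C(C)C(=O)O[C@H]1C[C@@](C)(O)C(=O)CC[C@](C)(O)CC(=O)/C1=C(/COC(C)=O)C(=O)OC
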